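**Strategy.** Everything rests on making the bond between the cyclopentane CH2 and the quaternary carbon C3 (flanked by two ring A ketones) while C3 is a malonate carbon esterified to the tertiary oxygen of the 2-hydroxypropan-2-yl group. That oxygen sits cis to one ring A carbonyl across the cyclopentane, so a six-membered lactone can serve as a temporary tether. One base treatment C-alkylates the malonate with the hindered primary tosylate (lactone closure) and then adds it to a pendant enone (cyclopentane closure), setting two stereocentres from one. The lactone later acylates a diketone dianion to build ring A; allylation and cationic cyclisation close the homoadamantane.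

Key step: step 11

Remark (assumption on drawing and labels): enolised tricarbonyl compounds are drawn as one tautomer. Ring A is C1 (benzoyl-bearing), C2, C3, C4, C5 (geranyl-bearing) and C9 (the carbonyl between C1 and C5); C6 (CH2), C7 (CH) and C8 (CMe2) complete the cyclohexanone ring.

**Step 1**
Reactants: 1 3,3-dimethylpent-4-enoic acid; 2 (4S)-4-benzyl-1,3-oxazolidin-2-one
Product: 4 (4S)-4-benzyl-3-(3,3-dimethylpent-4-enoyl)-1,3-oxazolidin-2-one, via mixed pivalic anhydride 3 (not isolated)
Conditions: t-BuCOCl, Et3N, THF, −20 °C; then 2, LiCl, −20 °C → rt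
Reagents that add atoms: none
Why: Mixed-anhydride N-acylation loads the Evans auxiliary; no stereocentre is formed.

**Step 2**
Reactants: 4; 5 benzyl chloromethyl ether
Product: 6 (4S)-4-benzyl-3-[(2R)-2-[(benzyloxy)methyl]-3,3-dimethylpent-4-enoyl]-1,3-oxazolidin-2-one
Conditions: TiCl4, i-Pr2NEt, CH2Cl2, 0 °C; then 5, 0 °C
Reagents that add atoms: none
Why: Evans alkylation of the chelated (Z)-titanium enolate with the oxocarbenium ion from 5 should occur on the face away from the benzyl group, setting the centre that becomes the CH(CMe2OH) carbon of the cyclopentane.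

**Step 3**
Reactants: 6
Product: 7 methyl (2R)-2-[(benzyloxy)methyl]-3,3-dimethylpent-4-enoate
Conditions: Sm(OTf)3 (cat.), MeOH, 50 °C
Reagents that add atoms: methanol, CO
Why: Lewis-acid-catalysed transesterification of the imide should release the auxiliary under neutral conditions, so the α-centre is not enolised.

**Step 4**
Reactants: 7
Product: 8 (3R)-3-[(benzyloxy)methyl]-2,4,4-trimethylhex-5-en-2-ol
Conditions: MeMgBr (excess), THF, 0 °C → reflux; aq. NH4Cl
Reagents that add atoms: methylmagnesium bromide, C[Mg]Br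
Why: Double Grignard addition to the ester should give the tertiary alcohol without touching the stereocentre.

**Step 5**
Reactants: 8
Product: 9 (2R)-3-methyl-2-(2-methylbut-3-en-2-yl)butane-1,3-diol
Conditions: Na, NH3 (l), THF, −78 °C; then NH4Cl
Reagents that add atoms: none
Why: Dissolving-metal cleavage of the benzyl ether should leave the isolated terminal alkene untouched.

**Step 6**
Reactants: 9
Product: 10 (2R)-3-hydroxy-3-methyl-2-(2-methylbut-3-en-2-yl)butyl 4-methylbenzenesulfonate
Conditions: TsCl, pyridine, CH2Cl2, 0 °C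
Reagents that add atoms: 4-methylbenzenesulfonyl chloride, Cc1ccc(cc1)S(=O)(=O)Cl
Why: Sulfonylation should be selective for the primary over the hindered tertiary hydroxyl.

**Step 7**
Reactants: 10; 11 methyl 3-chloro-3-oxopropanoate (methyl malonyl chloride)
Product: 12 methyl (3R)-2,4,4-trimethyl-3-[(tosyloxy)methyl]hex-5-en-2-yl propanedioate
Conditions: 11, pyridine, DMAP (cat.), CH2Cl2, 0 °C → rt
Reagents that add atoms: none
Why: Acylation of the tertiary alcohol through the reactive (methoxycarbonyl)ketene installs the malonate tether on the oxygen that ends as the free hydroxyl of the target.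

**Step 8**
Reactants: 13 3-hydroxy-3-methylbutan-2-one
Product: 14 1-bromo-3-hydroxy-3-methylbutan-2-one
Conditions: Br2, MeOH, 0 °C → rt
Reagents that add atoms: bromine, BrBr
Why: α-Bromination of the ketone can occur only at the methyl group, its single enolisable position.

**Step 9**
Reactants: 14
Product: 16 3-hydroxy-3-methyl-1-(triphenyl-λ5-phosphanylidene)butan-2-one, via phosphonium bromide 15 (not isolated)
Conditions: PPh3, toluene, rt; then aq. Na2CO3, CH2Cl2
Reagents that add atoms: triphenylphosphine, c1ccc(cc1)P(c1ccccc1)c1ccccc1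
Why: SN2 quaternisation of the phosphine by the α-bromo ketone and deprotonation should give the stabilised acyl ylide.

**Step 10**
Reactants: 12; 16
Product: 18 methyl (3R,5E)-8-hydroxy-2,4,4,8-tetramethyl-7-oxo-3-[(tosyloxy)methyl]non-5-en-2-yl propanedioate, via aldehyde 17 (not isolated)
Conditions: O3, CH2Cl2, −78 °C; PPh3, −78 °C → rt; then 16, toluene, 60 °C
Reagents that add atoms: none
Why: Ozonolysis of the vinyl group and an E-selective Wittig olefination with the stabilised ylide run without base, so malonate and tosylate should stay untouched.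

**Step 11**
Reactants: 18
Product: 20 methyl (1R,5S,7R)-7-(3-hydroxy-3-methyl-2-oxobutyl)-4,4,6,6-tetramethyl-2-oxo-3-oxabicyclo[3.2.1]octane-1-carboxylate, via monocyclic δ-lactone 19 (not isolated)
Conditions: Cs2CO3, NaI (cat.), MeCN, rt → 50 °C
Reagents that add atoms: none
Why: Cs2CO3 deprotonates the malonate CH2; the enolate displaces the primary sulfonate (iodide-assisted SN2, 6-exo-tet) to close the δ-lactone through the new C3–CH2 bond, and the α-carbomethoxy lactone enolate then adds to the (E)-enone (intramolecular Michael addition, 5-exo-trig) to close the cyclopentane through C3–CH. The closest known reaction types are intramolecular malonate alkylation to lactones and carbocycles and Michael-initiated ring closure. Because the lactone bridges the cyclopentane, its carbonyl and the C(Me)2–O carbon are necessarily cis, which fixes the quaternary C3 (lactone carbonyl becomes the C4 ketone, methyl ester becomes the C2 ketone). The new CH stereocentre should form in the bicyclo[3.2.1] transition state with the enone chain exo, anti to the lactone bridge; the Michael addition is reversible, so the exo epimer should also be the thermodynamic one. The step needs C- over O-alkylation (soft iodide leaving group, carbon-centred malonate reactivity) and alkylation before Michael addition (six- versus seven-membered transition state), both helped by the two gem-dimethyl groups on the tether.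

**Step 12**
Reactants: 20
Product: 21 methyl (1R,5S,7R)-7-(3-hydroxy-3-methyl-2-methylidenebutyl)-4,4,6,6-tetramethyl-2-oxo-3-oxabicyclo[3.2.1]octane-1-carboxylate
Conditions: Zn, CH2Br2, TiCl4, THF/CH2Cl2, 0 °C → rt
Reagents that add atoms: dibromomethane, BrCBr
Why: Takai–Lombardo methylenation should convert the only ketone into the 1,1-disubstituted alkene under non-basic conditions, avoiding retro-Michael opening and leaving ester and lactone intact.

**Step 13**
Reactants: 22 geranylacetone, (5E)-6,10-dimethylundeca-5,9-dien-2-one; 23 methyl benzoate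
Product: 24 (6E)-7,11-dimethyl-1-phenyldodeca-6,10-diene-1,3-dione
Conditions: NaH, THF, reflux; aq. HCl
Reagents that add atoms: none
Why: Crossed Claisen condensation of the methyl ketone with the non-enolisable ester should occur at the methyl group, which gives the more acidic 1,3-diketone.

**Step 14**
Reactants: 21; 24
Product: 26 (1R,3S,5S)-7-benzoyl-9-[(2E)-3,7-dimethylocta-2,6-dien-1-yl]-8,10-dihydroxy-1-(3-hydroxy-3-methyl-2-methylidenebutyl)-3-(2-hydroxypropan-2-yl)-2,2-dimethylspiro[4.5]deca-7,9-dien-6-one, via open-chain triketo ester 25 (not isolated)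
Conditions: 24, LiN(i-Pr)2 (2 equiv per 24, 1 extra equiv for the hydroxyl of 21), THF, −78 → 0 °C; then 21, −78 °C → rt; then Mg(OMe)2, MeOH, 60 °C; aq. HCl
Reagents that add atoms: none
Why: Harris-type polyketide assembly: the γ-carbon of the diketone dianion should acylate at the strained s-cis lactone (releasing the tertiary alcohol), and a magnesium-templated Claisen cyclisation of the central carbon onto the methyl ester (6-exo-trig) closes ring A with geranyl on C5 and benzoyl on C1, the spiro centre being fixed already.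

**Step 15**
Reactants: 26
Product: 27 bicyclic enol: C5 quaternary (geranyl and C6H2), seven-membered ring C3–CH–CH2–C7(=CMe2)–C6–C5–C4, C1 enolised benzoyl triketone
Conditions: Pd(PPh3)4 (cat.), Et3B (cat.), THF, 50 °C
Reagents that add atoms: none
Why: Tsuji–Trost allylation with the allylic alcohol activated by Et3B: the alkyl-bearing enol carbon C5 should attack the CH2 terminus of the π-allyl complex (as in the conversion of deoxyhumulones to lupulones, not the acyl-bearing C1), and the tether allows only the ring A face that carries the cyclopentane CH, which sets C5.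

**Step 16**
Reactants: 27
Product: 28 CNP0164095.2 (target)
Conditions: HCO2H, CH2Cl2, 0 °C → rt
Reagents that add atoms: none
Why: Biomimetic cation–olefin cyclisation: protonation of the tetrasubstituted alkene at the ring carbon gives the exocyclic tertiary cation, which the benzoyl-bearing enol carbon C1 should capture to close the cyclohexanone ring and the cage, C7 and C1 being able to form only with the cage geometry.

**Compound list**

1 | 3,3-dimethylpent-4-enoic acid | C=CC(C)(C)CC(=O)O | starting material
2 | (4S)-4-benzyl-1,3-oxazolidin-2-one | O=C1OC[C@H](Cc2ccccc2)N1 | starting material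
3 | 3,3-dimethylpent-4-enoic pivalic anhydride | C=CC(C)(C)CC(=O)OC(=O)C(C)(C)C | intermediate (not isolated)
4 | (4S)-4-benzyl-3-(3,3-dimethylpent-4-enoyl)-1,3-oxazolidin-2-one | C=CC(C)(C)CC(=O)N1C(=O)OC[C@@H]1Cc1ccccc1 | intermediate
5 | benzyl chloromethyl ether | ClCOCc1ccccc1 | starting material
6 | (4S)-4-benzyl-3-[(2R)-2-[(benzyloxy)methyl]-3,3-dimethylpent-4-enoyl]-1,3-oxazolidin-2-one | C=CC(C)(C)[C@@H](C(=O)N1C(=O)OC[C@@H]1Cc1ccccc1)COCc1ccccc1 | intermediate
7 | methyl (2R)-2-[(benzyloxy)methyl]-3,3-dimethylpent-4-enoate | C=CC(C)(C)[C@@H](C(=O)OC)COCc1ccccc1 | intermediate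
8 | (3R)-3-[(benzyloxy)methyl]-2,4,4-trimethylhex-5-en-2-ol | C=CC(C)(C)[C@@H](C(C)(C)O)COCc1ccccc1 | intermediate
9 | (2R)-3-methyl-2-(2-methylbut-3-en-2-yl)butane-1,3-diol | C=CC(C)(C)[C@@H](C(C)(C)O)CO | intermediate
10 | (2R)-3-hydroxy-3-methyl-2-(2-methylbut-3-en-2-yl)butyl 4-methylbenzenesulfonate | C=CC(C)(C)[C@@H](C(C)(C)O)COS(=O)(=O)c1ccc(C)cc1 | intermediate
11 | methyl 3-chloro-3-oxopropanoate | COC(=O)CC(=O)Cl | starting material
12 | methyl (3R)-2,4,4-trimethyl-3-[(tosyloxy)methyl]hex-5-en-2-yl propanedioate | C=CC(C)(C)[C@@H](C(C)(C)OC(=O)CC(=O)OC)COS(=O)(=O)c1ccc(C)cc1 | intermediate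
13 | 3-hydroxy-3-methylbutan-2-one | CC(=O)C(C)(C)O | starting material
14 | 1-bromo-3-hydroxy-3-methylbutan-2-one | BrCC(=O)C(C)(C)O | intermediate
15 | (3-hydroxy-3-methyl-2-oxobutyl)triphenylphosphonium bromide | CC(C)(O)C(=O)C[P+](c1ccccc1)(c1ccccc1)c1ccccc1.[Br-] | intermediate (not isolated)
16 | 3-hydroxy-3-methyl-1-(triphenyl-λ5-phosphanylidene)butan-2-one | CC(C)(O)C(=O)C=P(c1ccccc1)(c1ccccc1)c1ccccc1 | intermediate
17 | methyl (3R)-2,4,4-trimethyl-5-oxo-3-[(tosyloxy)methyl]pentan-2-yl propanedioate | O=CC(C)(C)[C@@H](C(C)(C)OC(=O)CC(=O)OC)COS(=O)(=O)c1ccc(C)cc1 | intermediate (not isolated)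
18 | methyl (3R,5E)-8-hydroxy-2,4,4,8-tetramethyl-7-oxo-3-[(tosyloxy)methyl]non-5-en-2-yl propanedioate | CC(C)(O)C(=O)/C=C/C(C)(C)[C@@H](C(C)(C)OC(=O)CC(=O)OC)COS(=O)(=O)c1ccc(C)cc1 | intermediate
19 | methyl (5S)-5-[(3E)-6-hydroxy-2,6-dimethyl-5-oxohept-3-en-2-yl]-6,6-dimethyl-2-oxooxane-3-carboxylate (both C3 epimers) | COC(=O)C1C[C@@H](C(C)(C)/C=C/C(=O)C(C)(C)O)C(C)(C)OC1=O | intermediate (not isolated)
20 | methyl (1R,5S,7R)-7-(3-hydroxy-3-methyl-2-oxobutyl)-4,4,6,6-tetramethyl-2-oxo-3-oxabicyclo[3.2.1]octane-1-carboxylate | CC(C)(O)C(=O)C[C@@H]1C(C)(C)[C@@H]2C[C@@]1(C(=O)OC)C(=O)OC2(C)C | intermediate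
21 | methyl (1R,5S,7R)-7-(3-hydroxy-3-methyl-2-methylidenebutyl)-4,4,6,6-tetramethyl-2-oxo-3-oxabicyclo[3.2.1]octane-1-carboxylate | CC(C)(O)C(=C)C[C@@H]1C(C)(C)[C@@H]2C[C@@]1(C(=O)OC)C(=O)OC2(C)C | intermediate
22 | geranylacetone, (5E)-6,10-dimethylundeca-5,9-dien-2-one | CC(C)=CCC/C(C)=C/CCC(C)=O | starting material
23 | methyl benzoate | COC(=O)c1ccccc1 | starting material
24 | (6E)-7,11-dimethyl-1-phenyldodeca-6,10-diene-1,3-dione | CC(C)=CCC/C(C)=C/CCC(=O)CC(=O)c1ccccc1 | intermediate
25 | methyl (1S,2R,4S)-1-{2-[(2E)-3,7-dimethylocta-2,6-dien-1-yl]-3,5-dioxo-5-phenylpentanoyl}-2-(3-hydroxy-3-methyl-2-methylidenebutyl)-4-(2-hydroxypropan-2-yl)-3,3-dimethylcyclopentane-1-carboxylate (epimers at the acyl α-carbon) | CC(C)(O)C(=C)C[C@@H]1C(C)(C)[C@@H](C(C)(C)O)C[C@@]1(C(=O)OC)C(=O)C(C/C=C(C)/CCC=C(C)C)C(=O)CC(=O)c1ccccc1 | intermediate (not isolated)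
26 | (1R,3S,5S)-7-benzoyl-9-[(2E)-3,7-dimethylocta-2,6-dien-1-yl]-8,10-dihydroxy-1-(3-hydroxy-3-methyl-2-methylidenebutyl)-3-(2-hydroxypropan-2-yl)-2,2-dimethylspiro[4.5]deca-7,9-dien-6-one | CC(C)(O)C(=C)C[C@@H]1C(C)(C)[C@@H](C(C)(C)O)C[C@]12C(=O)C(C(=O)c1ccccc1)=C(O)C(C/C=C(C)/CCC=C(C)C)=C2O | intermediate
27 | bicyclic enol: ring A with quaternary C5 (geranyl, C6H2) bridged to the cyclopentane CH through CH2–C(=CMe2)–CH2, cyclopentane spiro-fused at C3, C1 enolised benzoyl triketone, configuration as in the SMILES | CC(C)=CCC/C(C)=C/C[C@@]12CC(=C(C)C)C[C@@H]3C(C)(C)[C@@H](C(C)(C)O)C[C@]3(C1=O)C(=O)C(C(=O)c1ccccc1)=C2O | intermediate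
28 | CNP0164095.2, cyclopentane-fused homoadamantane triketone with C1 benzoyl, C5 geranyl and 2-hydroxypropan-2-yl | CC(C)=CCC/C(C)=C/C[C@@]12C[C@H]3C[C@@H]4C(C)(C)[C@@H](C(C)(C)O)C[C@]4(C1=O)C(=O)[C@@](C(=O)c1ccccc1)(C2=O)C3(C)C | target

**Total step count:** 16. **Longest linear sequence:** 13 (steps 1–7, 10–12, 14–16).

**Steps most likely to fail**

1. Step 16. The acid may protonate the trisubstituted alkenes of the geranyl chain (diene cyclisation), ionise the tertiary alcohol, or the enol may capture the cation at the ring carbon instead of the exocyclic one. The fallback introduces the geranyl chain last. It sets out from 21, which is combined with the dianion of commercial 1-phenylbutane-1,3-dione (LiN(i-Pr)2; then Mg(OMe)2, MeOH). This should give, through the open-chain triketo ester without geranyl F1, the spiro acyl-trione without geranyl F2. Closure with Pd(PPh3)4 and Et3B gives the bicyclic C5–H enol F3. Acid treatment, now free of the acid-sensitive diene so that a stronger acid can be chosen, gives the C5–H cage F4. Bridgehead deprotonation with lithium 2,2,6,6-tetramethylpiperidide and alkylation with geranyl bromide on the only open face of C5 comes back to the route at 28.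

2. Step 14. The hindered dianion may attack the methyl ester instead of the lactone, or may fail to add at all to an acyl group on a quaternary carbon. The fallback replaces the Claisen acylation by an aldol addition. It sets out from 21: i-Bu2AlH at −78 °C should reduce the strained lactone selectively to the lactol F4a is not used; the lactol is F5. The dianion of 24 then adds to the hydroxy-aldehyde form of the lactol, where the aldehyde is by far the most electrophilic site, to give the aldol adduct F6. Dess–Martin oxidation of the only secondary alcohol comes back to the route at 25, which is cyclised with Mg(OMe)2 to 26.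

3. Step 11. Displacement at the hindered primary carbon may be slow, so that Michael addition through a seven-membered transition state comes first and facial control at the new CH centre is lost, or the endo epimer may form. The fallback separates the two bond formations and closes the lactone before the enone exists. It sets out from 12: NaI in acetone gives the iodide F7, and Cs2CO3 in MeCN closes the vinyl-substituted δ-lactone F8. Ozonolysis gives the lactone aldehyde F9, and olefination with ylide 16 under neutral conditions gives 19, now isolated. A separate, equilibrating Michael addition with DBU then comes back to the route at 20.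

**Further compounds**

F1 | step 16 | methyl (1S,2R,4S)-1-(3,5-dioxo-5-phenylpentanoyl)-2-(3-hydroxy-3-methyl-2-methylidenebutyl)-4-(2-hydroxypropan-2-yl)-3,3-dimethylcyclopentane-1-carboxylate | CC(C)(O)C(=C)C[C@@H]1C(C)(C)[C@@H](C(C)(C)O)C[C@@]1(C(=O)OC)C(=O)CC(=O)CC(=O)c1ccccc1
F2 | step 16 | (1R,3S,5S)-7-benzoyl-8,10-dihydroxy-1-(3-hydroxy-3-methyl-2-methylidenebutyl)-3-(2-hydroxypropan-2-yl)-2,2-dimethylspiro[4.5]deca-7,9-dien-6-one | CC(C)(O)C(=C)C[C@@H]1C(C)(C)[C@@H](C(C)(C)O)C[C@]12C(=O)C(C(=O)c1ccccc1)=C(O)C=C2O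
F3 | step 16 | bicyclic enol as 27 with hydrogen in place of geranyl at C5 | [C@@H]12CC(=C(C)C)C[C@@H]3C(C)(C)[C@@H](C(C)(C)O)C[C@]3(C1=O)C(=O)C(C(=O)c1ccccc1)=C2O
F4 | step 16 | homoadamantane cage as 28 with hydrogen in place of geranyl at C5 | [C@@H]12C[C@H]3C[C@@H]4C(C)(C)[C@@H](C(C)(C)O)C[C@]4(C1=O)C(=O)[C@@](C(=O)c1ccccc1)(C2=O)C3(C)C
F5 | step 14 | methyl (1S,5S,7R)-2-hydroxy-7-(3-hydroxy-3-methyl-2-methylidenebutyl)-4,4,6,6-tetramethyl-3-oxabicyclo[3.2.1]octane-1-carboxylate (lactol, both anomers) | CC(C)(O)C(=C)C[C@@H]1C(C)(C)[C@@H]2C[C@@]1(C(=O)OC)C(O)OC2(C)C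
F6 | step 14 | methyl (1S,2R,4S)-1-{2-[(2E)-3,7-dimethylocta-2,6-dien-1-yl]-1-hydroxy-3,5-dioxo-5-phenylpentyl}-2-(3-hydroxy-3-methyl-2-methylidenebutyl)-4-(2-hydroxypropan-2-yl)-3,3-dimethylcyclopentane-1-carboxylate (mixture at the two new centres) | CC(C)(O)C(=C)C[C@@H]1C(C)(C)[C@@H](C(C)(C)O)C[C@@]1(C(=O)OC)C(O)C(C/C=C(C)/CCC=C(C)C)C(=O)CC(=O)c1ccccc1
F7 | step 11 | (3S)-3-(iodomethyl)-2,4,4-trimethylhex-5-en-2-yl methyl propanedioate | C=CC(C)(C)[C@@H](C(C)(C)OC(=O)CC(=O)OC)CI
F8 | step 11 | methyl (5S)-6,6-dimethyl-5-(2-methylbut-3-en-2-yl)-2-oxooxane-3-carboxylate (both C3 epimers) | COC(=O)C1C[C@@H](C(C)(C)C=C)C(C)(C)OC1=O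
F9 | step 11 | methyl (5S)-6,6-dimethyl-5-(2-methyl-1-oxopropan-2-yl)-2-oxooxane-3-carboxylate (both C3 epimers) | COC(=O)C1C[C@@H](C(C)(C)C=O)C(C)(C)OC1=O
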